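**Retrosynthetic overview**
1. Target 18 ← bis-MOM ether 17. The dimethylpyran ring is made last, by propargyl Claisen rearrangement and oxa-6π closure of the aryl 1,1-dimethylpropargyl ether 14 on O-4' of ring B.
2. Isoflavone core (10) ← acetal 9 ← 2'-hydroxychalcone 8, by thallium-mediated oxidative 1,2-aryl shift and acid closure of the pyranone ring C.
3. Chalcone 8 ← acetophenone 6 (ring A) + benzaldehyde 4 (ring B). This is the key C–C bond, made by intermolecular Claisen–Schmidt aldol condensation.
4. 6 ← 2,4-dihydroxyacetophenone. 4 ← 2,4,5-trimethoxybenzaldehyde by selective bis-demethylation and differentiated protection (4-OBn, 2-OMOM).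
5. Ring order: rings A and B are bought as arenes, ring C is closed in step 7, the pyran ring in step 11.

Assumption: the target SMILES has no stereocentre and no stereogenic double bond, so it is achiral and needs no enantiocontrol; the racemic centres in 7 and 9 and the E-alkene of 8 are erased later.

**Step 1**
Reactants: 1 2,4,5-trimethoxybenzaldehyde
Product: 2 2,4-dihydroxy-5-methoxybenzaldehyde
Conditions: AlCl3 (5 equiv), CH2Cl2, 0 °C → rt, 16 h; then ice/1 M HCl
Reagents that add atoms: none
Why: AlCl3 bound to the formyl oxygen cleaves the chelated ortho methyl ether and the para methyl ether conjugated to the complexed carbonyl, while the meta 5-OMe is not activated (Lewis-acid aryl methyl ether cleavage).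

**Step 2**
Reactants: 2 2,4-dihydroxy-5-methoxybenzaldehyde
Product: 3 4-(benzyloxy)-2-hydroxy-5-methoxybenzaldehyde
Conditions: BnBr (1.05 equiv), NaHCO3 (1.5 equiv), KI (cat.), MeCN, 80 °C
Reagents that add atoms: benzyl bromide, BrCc1ccccc1
Why: Williamson etherification with a weak base alkylates only the more acidic 4-OH (para to CHO), because the 2-OH is locked in a hydrogen bond to the formyl group.

**Step 3**
Reactants: 3 4-(benzyloxy)-2-hydroxy-5-methoxybenzaldehyde
Product: 4 4-(benzyloxy)-5-methoxy-2-(methoxymethoxy)benzaldehyde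
Conditions: MOMCl (1.5 equiv), iPr2NEt (2 equiv), CH2Cl2, 0 °C → reflux
Reagents that add atoms: chloromethyl methyl ether, COCCl
Why: O-alkylation of the remaining phenol with the reactive α-chloro ether gives a base-stable MOM acetal (MOM protection) that survives the aldol step.

**Step 4**
Reactants: 5 1-(2,4-dihydroxyphenyl)ethan-1-one (2,4-dihydroxyacetophenone)
Product: 6 1-[2-hydroxy-4-(methoxymethoxy)phenyl]ethan-1-one
Conditions: MOMCl (1.1 equiv), K2CO3 (1.5 equiv), acetone, rt
Reagents that add atoms: chloromethyl methyl ether, COCCl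
Why: Selective MOM protection (Williamson-type) of the non-chelated 4-OH leaves the ketone-chelated 2-OH free for the later pyranone closure.

**Step 5**
Reactants: 4 4-(benzyloxy)-5-methoxy-2-(methoxymethoxy)benzaldehyde, 6 1-[2-hydroxy-4-(methoxymethoxy)phenyl]ethan-1-one
Product: 8 (E)-3-[4-(benzyloxy)-5-methoxy-2-(methoxymethoxy)phenyl]-1-[2-hydroxy-4-(methoxymethoxy)phenyl]prop-2-en-1-one, via aldol adduct 7 (not isolated)
Conditions: KOH (50% aq, 10 equiv), EtOH, rt, 24–48 h; neutralise cold to pH 6 (AcOH)
Reagents that add atoms: none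
Why: Claisen–Schmidt aldol condensation of the methyl ketone enolate with the non-enolisable aldehyde, followed by E1cB dehydration, gives the thermodynamic E-enone, and the racemic carbinol centre of 7 is lost.

**Step 6**
Reactants: 8 the E-chalcone
Product: 9 2-[4-(benzyloxy)-5-methoxy-2-(methoxymethoxy)phenyl]-1-[2-hydroxy-4-(methoxymethoxy)phenyl]-3,3-dimethoxypropan-1-one (racemic)
Conditions: Tl(NO3)3·3H2O (1.2 equiv), MeOH–HC(OMe)3 (1:1), rt, 3–6 h; aq Na2SO3/NaHCO3, filter
Reagents that add atoms: methanol, CO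
Why: Trivalent thallium activates the enone C=C toward methanol and the very electron-rich trioxygenated aryl ring migrates 1,2 as monovalent thallium leaves (oxidative aryl rearrangement of a chalcone); the new centre is racemic and is erased in step 7.

**Step 7**
Reactants: 9 the β-keto dimethyl acetal
Product: 10 3-[4-(benzyloxy)-2-hydroxy-5-methoxyphenyl]-7-hydroxy-4H-chromen-4-one
Conditions: conc. HCl–MeOH (1:9), reflux, 2–3 h
Reagents that add atoms: none
Why: Acid ionises the acetal, the chelated ring A phenol closes the pyranone and methanol is eliminated (acetal cyclisation–elimination), and the same acid cleaves both MOM acetals, while benzyl and methyl ethers survive.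

**Step 8**
Reactants: 10 3-[4-(benzyloxy)-2-hydroxy-5-methoxyphenyl]-7-hydroxy-4H-chromen-4-one
Product: 11 3-[4-(benzyloxy)-5-methoxy-2-(methoxymethoxy)phenyl]-7-(methoxymethoxy)-4H-chromen-4-one
Conditions: MOMCl (3 equiv), iPr2NEt (4 equiv), CH2Cl2, 0 °C → reflux
Reagents that add atoms: chloromethyl methyl ether, COCCl
Why: MOM protection of both free phenols under non-nucleophilic amine base (the chromone is base-sensitive only to hydroxide or alkoxide) ensures that only O-4' is free after step 9.

**Step 9**
Reactants: 11 the 4'-benzyl bis-MOM isoflavone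
Product: 12 3-[4-hydroxy-5-methoxy-2-(methoxymethoxy)phenyl]-7-(methoxymethoxy)-4H-chromen-4-one
Conditions: H2 (1 atm), 10% Pd/C, EtOAc–MeOH, rt, stop at full debenzylation
Reagents that add atoms: none
Why: Catalytic hydrogenolysis cleaves the benzylic C–O bond much faster than it reduces the chromone C2=C3 bond, and MOM and methyl ethers are inert.

**Step 10**
Reactants: 12 the 4'-phenol, 13 3-chloro-3-methylbut-1-yne
Product: 14 3-{5-methoxy-2-(methoxymethoxy)-4-[(2-methylbut-3-yn-2-yl)oxy]phenyl}-7-(methoxymethoxy)-4H-chromen-4-one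
Conditions: DBU (3 equiv), CuCl2·2H2O (1 mol %), MeCN, 0 °C → rt
Reagents that add atoms: none
Why: Copper-catalysed propargylic substitution lets the phenoxide capture the tertiary propargylic electrophile at oxygen at low temperature, giving the aryl 1,1-dimethylpropargyl ether.

**Step 11**
Reactants: 14 the aryl 1,1-dimethylpropargyl ether
Product: 17 3-[8-methoxy-5-(methoxymethoxy)-2,2-dimethyl-2H-chromen-6-yl]-7-(methoxymethoxy)-4H-chromen-4-one, via allenylphenol 15 (not isolated), via ortho-quinone methide 16 (not isolated)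
Conditions: PhNEt2, 185 °C, 3 h, Ar
Reagents that add atoms: none
Why: Aromatic propargyl Claisen rearrangement to C-3' (the only open ortho position, since C-5' carries OMe) gives 15, a 1,5-hydrogen shift gives 16, and oxa-6π electrocyclisation closes the 2,2-dimethyl-2H-pyran on O-4'.

**Step 12**
Reactants: 17 the bis-MOM chromene
Product: 18 7-hydroxy-3-(5-hydroxy-8-methoxy-2,2-dimethyl-2H-chromen-6-yl)-4H-chromen-4-one (target)
Conditions: 3 M HCl (aq)–MeOH (1:5), 50 °C, 1–2 h
Reagents that add atoms: none
Why: Mild acid-catalysed acetal cleavage removes both MOM groups under conditions that the chromene alkene and the aryl methyl ether tolerate.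

**Compound list**
1 | 2,4,5-trimethoxybenzaldehyde | O=Cc1cc(OC)c(OC)cc1OC | starting material
2 | 2,4-dihydroxy-5-methoxybenzaldehyde | O=Cc1cc(OC)c(O)cc1O | intermediate
3 | 4-(benzyloxy)-2-hydroxy-5-methoxybenzaldehyde | O=Cc1cc(OC)c(OCc2ccccc2)cc1O | intermediate
4 | 4-(benzyloxy)-5-methoxy-2-(methoxymethoxy)benzaldehyde | O=Cc1cc(OC)c(OCc2ccccc2)cc1OCOC | intermediate
5 | 1-(2,4-dihydroxyphenyl)ethan-1-one | CC(=O)c1ccc(O)cc1O | starting material
6 | 1-[2-hydroxy-4-(methoxymethoxy)phenyl]ethan-1-one | CC(=O)c1ccc(OCOC)cc1O | intermediate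
7 | 3-[4-(benzyloxy)-5-methoxy-2-(methoxymethoxy)phenyl]-3-hydroxy-1-[2-hydroxy-4-(methoxymethoxy)phenyl]propan-1-one (racemic aldol adduct, not isolated) | O=C(CC(O)c1cc(OC)c(OCc2ccccc2)cc1OCOC)c1ccc(OCOC)cc1O | intermediate
8 | (E)-3-[4-(benzyloxy)-5-methoxy-2-(methoxymethoxy)phenyl]-1-[2-hydroxy-4-(methoxymethoxy)phenyl]prop-2-en-1-one | O=C(/C=C/c1cc(OC)c(OCc2ccccc2)cc1OCOC)c1ccc(OCOC)cc1O | intermediate
9 | 2-[4-(benzyloxy)-5-methoxy-2-(methoxymethoxy)phenyl]-1-[2-hydroxy-4-(methoxymethoxy)phenyl]-3,3-dimethoxypropan-1-one (racemic) | COC(OC)C(C(=O)c1ccc(OCOC)cc1O)c1cc(OC)c(OCc2ccccc2)cc1OCOC | intermediate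
10 | 3-[4-(benzyloxy)-2-hydroxy-5-methoxyphenyl]-7-hydroxy-4H-chromen-4-one | O=c1c(-c2cc(OC)c(OCc3ccccc3)cc2O)coc2cc(O)ccc12 | intermediate
11 | 3-[4-(benzyloxy)-5-methoxy-2-(methoxymethoxy)phenyl]-7-(methoxymethoxy)-4H-chromen-4-one | O=c1c(-c2cc(OC)c(OCc3ccccc3)cc2OCOC)coc2cc(OCOC)ccc12 | intermediate
12 | 3-[4-hydroxy-5-methoxy-2-(methoxymethoxy)phenyl]-7-(methoxymethoxy)-4H-chromen-4-one | O=c1c(-c2cc(OC)c(O)cc2OCOC)coc2cc(OCOC)ccc12 | intermediate
13 | 3-chloro-3-methylbut-1-yne | CC(C)(Cl)C#C | starting material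
14 | 3-{5-methoxy-2-(methoxymethoxy)-4-[(2-methylbut-3-yn-2-yl)oxy]phenyl}-7-(methoxymethoxy)-4H-chromen-4-one | O=c1c(-c2cc(OC)c(OC(C)(C)C#C)cc2OCOC)coc2cc(OCOC)ccc12 | intermediate
15 | 3-[4-hydroxy-5-methoxy-2-(methoxymethoxy)-3-(3-methylbuta-1,2-dien-1-yl)phenyl]-7-(methoxymethoxy)-4H-chromen-4-one (allenylphenol, not isolated) | O=c1c(-c2cc(OC)c(O)c(C=C=C(C)C)c2OCOC)coc2cc(OCOC)ccc12 | intermediate
16 | 3-[5-methoxy-2-(methoxymethoxy)-3-(3-methylbut-2-en-1-ylidene)-4-oxocyclohexa-1,5-dien-1-yl]-7-(methoxymethoxy)-4H-chromen-4-one (ortho-quinone methide, not isolated) | O=c1c(C2=C(OCOC)C(=CC=C(C)C)C(=O)C(OC)=C2)coc2cc(OCOC)ccc12 | intermediate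
17 | 3-[8-methoxy-5-(methoxymethoxy)-2,2-dimethyl-2H-chromen-6-yl]-7-(methoxymethoxy)-4H-chromen-4-one | COc1cc(-c2coc3cc(OCOC)ccc3c2=O)c(OCOC)c2c1OC(C)(C)C=C2 | intermediate
18 | 7-hydroxy-3-(5-hydroxy-8-methoxy-2,2-dimethyl-2H-chromen-6-yl)-4H-chromen-4-one | COc1cc(-c2coc3cc(O)ccc3c2=O)c(O)c2c1OC(C)(C)C=C2 | target

**Totals**
Total step count: 12. Longest linear sequence: 11 steps (steps 1–3, then 5–12); step 4 is the one-step side branch.

**Three steps most likely to fail, each with a fallback**

Step 1, selective double demethylation. The risks are stopping at the mono-phenol or also losing the 5-OMe. The fallback sets out from 1 and comes back at 2, making the two cleavages by two different mechanisms. BCl3 (1.1 equiv, CH2Cl2, −78 → 0 °C) removes only the formyl-chelated ortho methyl ether and gives 2-hydroxy-4,5-dimethoxybenzaldehyde F1. NaSEt (excess, DMF, 110 °C) then demethylates by SN2 attack at the one remaining methyl ether whose phenoxide is conjugated to the formyl group (the para one), giving 2.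

Step 6, oxidative aryl shift. The risks are over-oxidation of the very electron-rich ring B, aurone formation, and MOM loss caused by the HNO3 that is released. The fallback sets out from 8 and comes back at 10 by the chalcone-epoxide route, in which the aroyl group migrates instead of the aryl group and no thallium is used. The chelated phenol of 8 is capped (NaH, MOMCl, DMF, 0 °C) to give the fully protected chalcone (E)-3-[4-(benzyloxy)-5-methoxy-2-(methoxymethoxy)phenyl]-1-[2,4-bis(methoxymethoxy)phenyl]prop-2-en-1-one F2. Weitz–Scheffer epoxidation (H2O2, NaOH, MeOH–acetone, 0 °C) gives the racemic trans-epoxide F3. BF3·OEt2 (CH2Cl2, −20 °C) ionises the benzylic C–O bond and triggers a 1,2-aroyl shift to the α-formyl deoxybenzoin F4. HCl/MeOH at reflux then removes the three MOM groups and cyclodehydrates to 10.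

Step 10, etherification with a tertiary propargylic chloride. The risks are elimination of 13 to the enyne and low conversion of the hindered guaiacol-type phenol. The fallback sets out from 12 and comes back at 17, building the pyran ring in one operation. 12 is condensed with 1,1-diethoxy-3-methylbut-2-ene in 3-picoline at 140 °C: ortho C-alkylation and loss of ethanol give the same ortho-quinone methide 16, which closes by oxa-6π electrocyclisation. Only C-3' is open next to the free O-4', so the regiochemistry is unchanged. No new isolable compound is made on this path (entered below as F0).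

**Further compounds**
F1 | step 1 | 2-hydroxy-4,5-dimethoxybenzaldehyde | O=Cc1cc(OC)c(OC)cc1O
F2 | step 6 | (E)-3-[4-(benzyloxy)-5-methoxy-2-(methoxymethoxy)phenyl]-1-[2,4-bis(methoxymethoxy)phenyl]prop-2-en-1-one | O=C(/C=C/c1cc(OC)c(OCc2ccccc2)cc1OCOC)c1ccc(OCOC)cc1OCOC
F3 | step 6 | trans-{3-[4-(benzyloxy)-5-methoxy-2-(methoxymethoxy)phenyl]oxiran-2-yl}[2,4-bis(methoxymethoxy)phenyl]methanone (racemic, one enantiomer drawn) | O=C([C@@H]1O[C@H]1c1cc(OC)c(OCc2ccccc2)cc1OCOC)c1ccc(OCOC)cc1OCOC
F4 | step 6 | 2-[4-(benzyloxy)-5-methoxy-2-(methoxymethoxy)phenyl]-3-[2,4-bis(methoxymethoxy)phenyl]-3-oxopropanal (racemic) | O=CC(C(=O)c1ccc(OCOC)cc1OCOC)c1cc(OC)c(OCc2ccccc2)cc1OCOC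
F0 | step 10 | none | none
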